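The pyridine ring is not bought but built: numbering it N1, C3 (decyl) and C5 (decanoyl), carbon C5 is attached to two one-carbon units, ring atom C4 and the exocyclic carbonyl carbon, which is the signature of a twofold Vilsmeier formylation at an acetyl methyl group. The key step therefore heats (E)-N-(dodec-1-en-1-yl)acetamide with POCl3/DMF, creating C5–C4, C4–C3 and the C5–CHO bond and closing the ring in one operation; amide activation leaves a removable chlorine on C6. The precursor is simply the enamide of dodecanal and acetamide, which supplies N1, C2, decyl-bearing C3, C6 and C5. Nonyl Grignard addition, dechlorination and oxidation then complete the ketone.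

Key step: step 2

Remark: the cationic intermediates of the key step are drawn as dichlorophosphates, and the two carbinols on the way to the ketone are handled as racemates because the final oxidation removes their only stereocentre.

Step 1
Reactants: 1 dodecanal; 2 acetamide
Product: 4 (E)-N-(dodec-1-en-1-yl)acetamide, via bisamide 3 (not isolated)
Conditions: 2 (2.5 equiv), TsOH·H2O (cat.), PhMe, reflux, Dean–Stark; then neat, ca. 190 °C, reduced pressure; crystallisation from hexane
Reagents that add atoms: none
Why: Acid-catalysed condensation of the aldehyde with two molecules of the primary amide (amidoalkylation) should give geminal bisamide 3, and thermal β-elimination of one acetamide from it, the classical bisamide-cracking route to enamides, should deliver the N-alkenylamide with the E geometry favoured under these equilibrating conditions; no stereocentre is formed.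

Step 2
Reactants: 4 (E)-N-(dodec-1-en-1-yl)acetamide; 5 N,N-dimethylformamide
Product: 10 2-chloro-5-decylpyridine-3-carbaldehyde, via chloroiminium salt 6 (not isolated), via imidoyl chloride 7 (not isolated), via vinamidinium salt 8 (not isolated), via pyridylmethaniminium salt 9 (not isolated)
Conditions: POCl3 (7 equiv), DMF (3 equiv), 0 °C then 75 °C; ice–water
Reagents that add atoms: phosphoryl chloride, O=P(Cl)(Cl)Cl; water, O
Why: POCl3 converts DMF into chloroiminium salt 6 and the secondary amide into imidoyl chloride 7, and the N-(1-chlorovinyl)enamine tautomer of 7 is formylated twice by 6 at the former acetyl methyl carbon (C5 in the target numbering) to give vinamidinium salt 8. The decyl-bearing enamide carbon C3 then bonds to the iminium carbon C4 of one arm in a 6-exo-trig Mannich-type closure, which may equally be viewed as a 6π-electrocyclisation of the azatriene C3=C2–N1=C6(Cl)–C5=C4, and loss of dimethylamine aromatises the ring to 9. The aqueous quench hydrolyses the surviving iminium arm of 9 to the aldehyde of 10, while the chlorine from amide activation stays on C6. The closest known reaction type is the Vilsmeier–Haack cyclisation of acetanilides to 2-chloroquinoline-3-carbaldehydes and of N-alkenylacetamides to 2-chloropyridine-3-carbaldehydes. Only this one ring is closed, through carbon alone because both N–C bonds are already present in 4, and no stereocentre is created, the alkene geometry being erased so that any Z isomer converges on the same product. Two selectivities are required: C5 must be formylated twice before the ring closes, which a generous excess of the chloroiminium reagent and heating should ensure, and the ring must close at C3 alone, which is inherent because no other nucleophilic carbon can reach the iminium arm through a six-membered transition state; C2, derived from the aldehyde carbon, keeps its hydrogen.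

Step 3
Reactants: 10 2-chloro-5-decylpyridine-3-carbaldehyde; 11 1-bromononane
Product: 14 rac-1-(2-chloro-5-decylpyridin-3-yl)decan-1-ol, via nonylmagnesium bromide 12 (not isolated), via bromomagnesium alkoxide 13 (not isolated)
Conditions: 11, Mg, I2 (cat.), THF, reflux; then 10, THF, −78 → 0 °C; aq NH4Cl
Reagents that add atoms: none
Why: Grignard 1,2-addition to the non-enolisable heteroaryl aldehyde should be much faster at low temperature than displacement of the 2-chloride or addition to the ring, and the new carbinol stereocentre is formed without control as a racemate, which is immaterial because step 5 converts it into the ketone.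

Step 4
Reactants: 14 rac-1-(2-chloro-5-decylpyridin-3-yl)decan-1-ol
Product: 15 rac-1-(5-decylpyridin-3-yl)decan-1-ol
Conditions: HCO2NH4 (5 equiv), 10% Pd/C, MeOH, 60 °C
Reagents that add atoms: none
Why: In this catalytic transfer hydrogenolysis zerovalent palladium should insert into the C–Cl bond alpha to the ring nitrogen and formate should deliver the hydride, while the secondary pyridyl carbinol and the alkyl chains are inert; doing it before the oxidation keeps the ketone away from the reducing medium and from ammonia.

Step 5
Reactants: 15 rac-1-(5-decylpyridin-3-yl)decan-1-ol
Product: 16 1-(5-decylpyridin-3-yl)decan-1-one (target)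
Conditions: Dess–Martin periodinane (1.3 equiv), CH2Cl2, rt
Reagents that add atoms: none
Why: Dess–Martin oxidation of the secondary alcohol should proceed by ligand exchange at iodine and loss of the carbinol hydrogen under nearly neutral conditions that leave the pyridine nitrogen and the alkyl chains untouched, and it removes the only stereocentre.

Compound list
1 | dodecanal | CCCCCCCCCCCC=O | starting material
2 | acetamide | CC(N)=O | starting material
3 | N,N'-(dodecane-1,1-diyl)diacetamide (bisamide) | CCCCCCCCCCCC(NC(C)=O)NC(C)=O | intermediate (not isolated)
4 | (E)-N-(dodec-1-en-1-yl)acetamide | CCCCCCCCCC/C=C/NC(C)=O | intermediate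
5 | N,N-dimethylformamide | CN(C)C=O | starting material
6 | N-(chloromethylidene)-N-methylmethanaminium dichlorophosphate (chloroiminium salt) | C[N+](C)=CCl.[O-]P(=O)(Cl)Cl | intermediate (not isolated)
7 | N-[(E)-dodec-1-en-1-yl]ethanimidoyl chloride | CCCCCCCCCC/C=C/N=C(C)Cl | intermediate (not isolated)
8 | N-[2-{chloro[(E)-dodec-1-en-1-ylimino]methyl}-3-(dimethylamino)prop-2-en-1-ylidene]-N-methylmethanaminium dichlorophosphate (vinamidinium salt) | CCCCCCCCCC/C=C/N=C(Cl)C(=CN(C)C)C=[N+](C)C.[O-]P(=O)(Cl)Cl | intermediate (not isolated)
9 | N-[(2-chloro-5-decylpyridin-3-yl)methylidene]-N-methylmethanaminium dichlorophosphate | CCCCCCCCCCc1cnc(Cl)c(C=[N+](C)C)c1.[O-]P(=O)(Cl)Cl | intermediate (not isolated)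
10 | 2-chloro-5-decylpyridine-3-carbaldehyde | CCCCCCCCCCc1cnc(Cl)c(C=O)c1 | intermediate
11 | 1-bromononane | CCCCCCCCCBr | starting material
12 | nonylmagnesium bromide | CCCCCCCCC[Mg]Br | intermediate (not isolated)
13 | bromomagnesium 1-(2-chloro-5-decylpyridin-3-yl)decan-1-olate (racemic) | CCCCCCCCCCc1cnc(Cl)c(C(O[Mg]Br)CCCCCCCCC)c1 | intermediate (not isolated)
14 | rac-1-(2-chloro-5-decylpyridin-3-yl)decan-1-ol | CCCCCCCCCCc1cnc(Cl)c(C(O)CCCCCCCCC)c1 | intermediate
15 | rac-1-(5-decylpyridin-3-yl)decan-1-ol | CCCCCCCCCCc1cncc(C(O)CCCCCCCCC)c1 | intermediate
16 | 1-(5-decylpyridin-3-yl)decan-1-one | CCCCCCCCCCc1cncc(C(=O)CCCCCCCCC)c1 | target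

Total step count: 5
Longest linear sequence: 5 steps (1 → 4 → 10 → 14 → 15 → 16)

Steps most likely to fail

Step 2 (key step).
- What may go wrong: the chloroiminium reagent may attack the enamide carbon C3, or acid may hydrolyse or oligomerise the secondary enamide, before the amide oxygen is activated. Ring closure may also overtake the second formylation, so that the formyl arm is lost.
- Fallback: it sets out from 1 and carries the nitrogen as a tertiary N-benzyl amide, the substrate class for which closure to 5-alkyl-2-chloropyridines and their 3-carbaldehydes is established. Condensation of 1 with benzylamine (MgSO4, CH2Cl2) should give N-benzyldodecan-1-imine F1. N-Acetylation with Ac2O/Et3N in warm toluene, with tautomerisation, should give N-benzyl-N-[(E)-dodec-1-en-1-yl]acetamide F2. Under POCl3/DMF the tertiary amide, which is activated faster and as an α-chloroiminium ion, should be formylated twice and cyclised to 1-benzyl-2-chloro-5-decyl-3-[(dimethyliminio)methyl]pyridinium dichloride F3. Chloride then removes the benzyl group as benzyl chloride, and the fallback comes back to the route at 9 and, after the aqueous quench, at 10.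

Step 1.
- What may go wrong: acid-promoted aldol self-condensation of the enolisable aldehyde, incomplete cracking of the bisamide, or oligomerisation of the enamide during thermolysis.
- Fallback: it sets out from 2, which is added across commercial dodec-1-yne by ruthenium-catalysed anti-Markovnikov hydroamidation (Ru(cod)(2-methylallyl)2, 1,4-bis(dicyclohexylphosphino)butane, Yb(OTf)3, DMF, 60 °C). This should give (Z)-N-(dodec-1-en-1-yl)acetamide F4. Base-mediated isomerisation in the same pot (Et3N, molecular sieves, 110 °C) should convert it into 4, where the route is rejoined. Incomplete isomerisation would be harmless, since step 2 erases the alkene geometry.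

Step 4.
- What may go wrong: poisoning of the heterogeneous catalyst by the pyridine nitrogen, leading to stalled hydrogenolysis, or, on forcing, partial saturation of the ring or loss of the pyridylic hydroxyl group.
- Fallback: it sets out from 14 and inverts the order of the last two operations. Dess–Martin oxidation should give 1-(2-chloro-5-decylpyridin-3-yl)decan-1-one F5, whose C–Cl bond is activated toward oxidative addition by the ortho acyl group as well as by the ring nitrogen. Homogeneous hydrodechlorination with Pd(PPh3)4 and HCO2Na in DMF at 100 °C, a system that does not reduce ketones, should then give 16 directly.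

Further compounds
F1 | step 2 | N-benzyldodecan-1-imine | CCCCCCCCCCC/C=N/Cc1ccccc1
F2 | step 2 | N-benzyl-N-[(E)-dodec-1-en-1-yl]acetamide | CCCCCCCCCC/C=C/N(Cc1ccccc1)C(C)=O
F3 | step 2 | 1-benzyl-2-chloro-5-decyl-3-[(dimethyliminio)methyl]pyridinium dichloride | CCCCCCCCCCc1c[n+](Cc2ccccc2)c(Cl)c(C=[N+](C)C)c1.[Cl-].[Cl-]
F4 | step 1 | (Z)-N-(dodec-1-en-1-yl)acetamide | CCCCCCCCCC/C=C\NC(C)=O
F5 | step 4 | 1-(2-chloro-5-decylpyridin-3-yl)decan-1-one | CCCCCCCCCCc1cnc(Cl)c(C(=O)CCCCCCCCC)c1
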